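**Retrosynthetic overview**

1. Target ⇐ Mitsunobu esterification with tiglic acid (inversion at C6) of the 6-epi macrocyclic alcohol.
2. Ten-membered carbocycle (ring C, formed last) ⇐ ring-closing metathesis making the Z C4=C5 olefin from an isopropenyl-furanone / vinyl-carbinol diene.
3. α-Methylene-γ-lactone (ring B) and the C7–C8 bond ⇐ chromium-mediated allylation–lactonisation joining fragment A (furanone aldehyde, C1–C4 and C8–C10) with fragment B (2-(bromomethyl)dienoate, C5–C7 and C11–C13).
4. Fragment A ⇐ (R)-lactic acid (Seebach alkylation sets C10), enyne acetylide addition, gold cyclisation to the furanone (ring A, formed first). Fragment B ⇐ acrolein + methyl propiolate (asymmetric alkynylation sets C6 as its epimer).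
5. Ring order: furanone A → lactone B → carbocycle C.

Assumption: locants C1–C15 follow germacrane numbering (C1 ketone, C3–O–C10 ether bridge, C12 lactone carbonyl on O8, ester on C6); CIP labels are those of each compound as drawn.

**Route**

Step 1
Reactants: 1 (R)-lactic acid; 2 pivaldehyde
Product: 3 (2R,5R)-2-tert-butyl-5-methyl-1,3-dioxolan-4-one
Conditions: TsOH·H2O (cat.), H2SO4 (cat.), pentane, reflux (Dean–Stark); recrystallisation, pentane, −78 °C
Reagents that add atoms: none
Why: Acid-catalysed acetalisation (Seebach self-regeneration of stereocentres) gives the dioxolanone whose new acetal centre settles cis to the methyl group under thermodynamic control and crystallisation, storing the lactate configuration at C2 of the ring.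

Step 2
Reactants: 3 (2R,5R)-2-tert-butyl-5-methyl-1,3-dioxolan-4-one; 4 prenyl bromide (1-bromo-3-methylbut-2-ene)
Product: 6 (2R,5S)-2-tert-butyl-5-methyl-5-(3-methylbut-2-en-1-yl)-1,3-dioxolan-4-one, via lithium enolate 5 (not isolated)
Conditions: LiN(iPr)2, THF, −78 °C; then 4, −78 → −20 °C
Reagents that add atoms: none
Why: The tert-butyl acetal shields one face of enolate 5, so SN2 alkylation by the primary allylic bromide occurs trans to tert-butyl and creates the quaternary carbon (future C10, S) with high selectivity (Seebach alkylation).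

Step 3
Reactants: 6 (2R,5S)-2-tert-butyl-5-methyl-5-(3-methylbut-2-en-1-yl)-1,3-dioxolan-4-one; 7 2-methylbut-1-en-3-yne
Product: 10 (6S)-6-hydroxy-2,6,9-trimethyldeca-1,8-dien-3-yn-5-one, via lithium acetylide 8 (not isolated), via lithium hemiketal alkoxide 9 (not isolated)
Conditions: 7, n-BuLi, THF, −78 °C; then 6, −78 °C; aq. NH4Cl, −78 °C → rt
Reagents that add atoms: none
Why: 1,2-Addition of the lithium acetylide to the lactone-type carbonyl stops at tetrahedral alkoxide 9 at −78 °C, and protonation collapses it with loss of pivaldehyde to the α′-hydroxy ynone without touching the quaternary centre.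

Step 4
Reactants: 10 (6S)-6-hydroxy-2,6,9-trimethyldeca-1,8-dien-3-yn-5-one
Product: 11 (2S)-2-methyl-2-(3-methylbut-2-en-1-yl)-5-(prop-1-en-2-yl)furan-3(2H)-one
Conditions: (4-CF3C6H4)3PAuCl (5 mol %), AgOTf (AgOSO2CF3, 5 mol %), toluene, rt
Reagents that add atoms: none
Why: Carbophilic gold activation of the ynone triggers 5-endo-dig attack of the tertiary hydroxyl (cycloisomerisation) to give the 3(2H)-furanone, the quaternary centre being a spectator.

Step 5
Reactants: 11 (2S)-2-methyl-2-(3-methylbut-2-en-1-yl)-5-(prop-1-en-2-yl)furan-3(2H)-one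
Product: 13 2-[(2S)-2-methyl-3-oxo-5-(prop-1-en-2-yl)-2,3-dihydrofuran-2-yl]acetaldehyde, via vicinal diol 12 (not isolated)
Conditions: OsO4 (2 mol %), NaIO4 (4 equiv), 2,6-lutidine, dioxane/H2O 3:1, rt
Reagents that add atoms: sodium periodate, [Na+].[O-]I(=O)(=O)=O; osmium tetroxide (catalytic oxygen carrier), O=[Os](=O)(=O)=O
Why: Lemieux–Johnson oxidation, in which OsO4 dihydroxylates the electron-rich trisubstituted prenyl olefin much faster than the electron-poor isopropenyl and furanone double bonds and periodate cleaves diol 12, while 2,6-lutidine keeps the medium mild so the β-alkoxy aldehyde does not eliminate.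

Step 6
Reactants: 14 acrolein; 15 methyl propiolate
Product: 17 methyl (4R)-4-hydroxyhex-5-en-2-ynoate, via methylzinc acetylide 16 (not isolated)
Conditions: Me2Zn (3 equiv), (S,S)-ProPhenol (10 mol %), toluene, 4 °C; aq. NH4Cl
Reagents that add atoms: none
Why: Trost ProPhenol–zinc asymmetric alkynylation, in which the dinuclear zinc catalyst delivers alkynylzinc 16 to the Si face of acrolein in a 1,2-fashion and sets the carbinol as R (deliberately the epimer of C6 of the target; the antipodal ligand would give S).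

Step 7
Reactants: 17 methyl (4R)-4-hydroxyhex-5-en-2-ynoate
Product: 18 methyl (4R)-4-(triethylsilyloxy)hex-5-en-2-ynoate
Conditions: Et3SiCl, imidazole, CH2Cl2, 0 °C
Reagents that add atoms: chlorotriethylsilane, CC[Si](Cl)(CC)CC
Why: Silylation masks the hydroxyl so it cannot lactonise onto the cis ester formed next or interfere with the organometallic steps, and the stereocentre is untouched.

Step 8
Reactants: 18 methyl (4R)-4-(triethylsilyloxy)hex-5-en-2-ynoate; 19 formaldehyde (gas, from paraformaldehyde)
Product: 21 methyl (2Z,4R)-2-(hydroxymethyl)-4-(triethylsilyloxy)hexa-2,5-dienoate, via vinylalane 20 (not isolated)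
Conditions: iBu2AlH, HMPA, THF, 0 °C; then CH2O, 0 °C → rt; aq. KNaC4H4O6 (potassium sodium tartrate)
Reagents that add atoms: none
Why: Conjugate syn-hydroalumination of the ynoate places hydrogen and aluminium cis, so trapping vinylalane 20 with formaldehyde with retention gives the Baylis–Hillman-type 2-(hydroxymethyl) enoate in which the C4 substituent is cis to the ester (Z).

Step 9
Reactants: 21 methyl (2Z,4R)-2-(hydroxymethyl)-4-(triethylsilyloxy)hexa-2,5-dienoate
Product: 22 methyl (2E,4R)-2-(bromomethyl)-4-(triethylsilyloxy)hexa-2,5-dienoate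
Conditions: CBr4, PPh3, CH2Cl2, 0 °C
Reagents that add atoms: tetrabromomethane, BrC(Br)(Br)Br
Why: The Appel reaction converts the primary allylic alcohol to the bromide by SN2 at CH2 without allylic transposition, preserving the olefin geometry (the E label only reflects the CIP change) and the silyloxy stereocentre.

Step 10
Reactants: 13 2-[(2S)-2-methyl-3-oxo-5-(prop-1-en-2-yl)-2,3-dihydrofuran-2-yl]acetaldehyde; 22 methyl (2E,4R)-2-(bromomethyl)-4-(triethylsilyloxy)hexa-2,5-dienoate
Product: 25 (4S,5S)-4-[(1R)-1-hydroxyprop-2-en-1-yl]-3-methylidene-5-{[(2S)-2-methyl-3-oxo-5-(prop-1-en-2-yl)-2,3-dihydrofuran-2-yl]methyl}oxolan-2-one, via allylchromium dichloride 23 (not isolated), via silyl ether lactone 24 (not isolated)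
Conditions: CrCl2 (4 equiv), THF, rt; 1 M HCl work-up, 0 °C → rt
Reagents that add atoms: none
Why: Nozaki–Hiyama (Barbier-type) allylation–lactonisation, in which allylchromium 23 adds through its γ-carbon via a chair Zimmerman–Traxler transition state with the C6 substituent (trans to CH2Cr) equatorial, giving the anti C7/C8 relationship, and reacts anti to the C6–O bond of the A(1,3)-locked conformer (Felkin-type control), so C7 and C8 are both set relative to C6 before the alkoxide closes onto the methyl ester to trans-lactone 24 and the acidic work-up removes the silyl group.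

Step 11
Reactants: 25 (4S,5S)-4-[(1R)-1-hydroxyprop-2-en-1-yl]-3-methylidene-5-{[(2S)-2-methyl-3-oxo-5-(prop-1-en-2-yl)-2,3-dihydrofuran-2-yl]methyl}oxolan-2-one
Product: 26 (4Z,6R,7S,8S,10S)-6-hydroxy-3,10-epoxy-1-oxogermacra-2,4,11(13)-trien-12,8-olide
Conditions: second-generation Hoveyda–Grubbs catalyst (15 mol %), 1,4-benzoquinone (20 mol %), toluene (1 mM), 80 °C
Reagents that add atoms: none
Why: Ring-closing metathesis, in which the ruthenium carbene loads on the monosubstituted vinyl group and closes onto the isopropenyl group to form the ten-membered ring, whose furanone bridge allows only the Z trisubstituted C4=C5 olefin; it is run before esterification because an allylic tiglate would cyclise to a butenolide, and the electron-poor exocyclic methylene is inert.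

Step 12
Reactants: 26 (4Z,6R,7S,8S,10S)-6-hydroxy-3,10-epoxy-1-oxogermacra-2,4,11(13)-trien-12,8-olide; 27 tiglic acid ((2E)-2-methylbut-2-enoic acid)
Product: 28 (4Z,6S,7R,8S,10S)-3,10-epoxy-6-[(2E)-2-methylbut-2-enoyloxy]-1-oxogermacra-2,4,11(13)-trien-12,8-olide
Conditions: 27, PPh3, DIAD, toluene, 0 °C → rt
Reagents that add atoms: none
Why: Mitsunobu esterification, in which SN2 displacement of the activated 6R hydroxyl by tiglate inverts C6 to the required S configuration and installs the ester in one operation, leaving C7, C8, C10 and both olefin geometries unchanged.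

**Compound list**

1 | (R)-lactic acid | C[C@@H](O)C(=O)O | starting material
2 | pivaldehyde | CC(C)(C)C=O | starting material
3 | (2R,5R)-2-tert-butyl-5-methyl-1,3-dioxolan-4-one | C[C@H]1O[C@@H](C(C)(C)C)OC1=O | intermediate
4 | prenyl bromide (1-bromo-3-methylbut-2-ene) | CC(C)=CCBr | starting material
5 | lithium (2R)-2-tert-butyl-5-methyl-1,3-dioxol-4-olate (enolate of 3) | CC1=C([O-])O[C@H](C(C)(C)C)O1.[Li+] | intermediate
6 | (2R,5S)-2-tert-butyl-5-methyl-5-(3-methylbut-2-en-1-yl)-1,3-dioxolan-4-one | C[C@@]1(CC=C(C)C)O[C@@H](C(C)(C)C)OC1=O | intermediate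
7 | 2-methylbut-1-en-3-yne | C=C(C)C#C | starting material
8 | lithium 3-methylbut-3-en-1-yn-1-ide | [Li+].[C-]#CC(C)=C | intermediate
9 | lithium (2R,5S)-2-tert-butyl-5-methyl-5-(3-methylbut-2-en-1-yl)-4-(3-methylbut-3-en-1-yn-1-yl)-1,3-dioxolan-4-olate (C4 not defined) | C[C@@]1(CC=C(C)C)O[C@@H](C(C)(C)C)OC1([O-])C#CC(C)=C.[Li+] | intermediate
10 | (6S)-6-hydroxy-2,6,9-trimethyldeca-1,8-dien-3-yn-5-one | C=C(C)C#CC(=O)[C@@](C)(O)CC=C(C)C | intermediate
11 | (2S)-2-methyl-2-(3-methylbut-2-en-1-yl)-5-(prop-1-en-2-yl)furan-3(2H)-one | CC(C)=CC[C@]1(C)OC(=CC1=O)C(C)=C | intermediate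
12 | (2S)-2-(2,3-dihydroxy-3-methylbutyl)-2-methyl-5-(prop-1-en-2-yl)furan-3(2H)-one (carbinol epimers) | CC(C)(O)C(O)C[C@]1(C)OC(=CC1=O)C(C)=C | intermediate
13 | 2-[(2S)-2-methyl-3-oxo-5-(prop-1-en-2-yl)-2,3-dihydrofuran-2-yl]acetaldehyde (fragment A) | O=CC[C@]1(C)OC(=CC1=O)C(C)=C | intermediate
14 | acrolein | C=CC=O | starting material
15 | methyl propiolate | C#CC(=O)OC | starting material
16 | methyl 3-(methylzincio)prop-2-ynoate (CH3ZnC≡CCO2CH3) | C[Zn]C#CC(=O)OC | intermediate
17 | methyl (4R)-4-hydroxyhex-5-en-2-ynoate | C=C[C@@H](O)C#CC(=O)OC | intermediate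
18 | methyl (4R)-4-(triethylsilyloxy)hex-5-en-2-ynoate | C=C[C@@H](O[Si](CC)(CC)CC)C#CC(=O)OC | intermediate
19 | formaldehyde | C=O | starting material
20 | methyl (2E,4R)-2-(diisobutylalumanyl)-4-(triethylsilyloxy)hexa-2,5-dienoate | C=C[C@@H](O[Si](CC)(CC)CC)/C=C(\C(=O)OC)[Al](CC(C)C)CC(C)C | intermediate
21 | methyl (2Z,4R)-2-(hydroxymethyl)-4-(triethylsilyloxy)hexa-2,5-dienoate | C=C[C@@H](O[Si](CC)(CC)CC)/C=C(\C(=O)OC)CO | intermediate
22 | methyl (2E,4R)-2-(bromomethyl)-4-(triethylsilyloxy)hexa-2,5-dienoate (fragment B) | C=C[C@@H](O[Si](CC)(CC)CC)/C=C(\C(=O)OC)CBr | intermediate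
23 | methyl (2E,4R)-2-[(dichlorochromio)methyl]-4-(triethylsilyloxy)hexa-2,5-dienoate | C=C[C@@H](O[Si](CC)(CC)CC)/C=C(\C(=O)OC)C[Cr](Cl)Cl | intermediate
24 | (4R,5S)-3-methylidene-5-{[(2S)-2-methyl-3-oxo-5-(prop-1-en-2-yl)-2,3-dihydrofuran-2-yl]methyl}-4-[(1R)-1-(triethylsilyloxy)prop-2-en-1-yl]oxolan-2-one | C=C1C(=O)O[C@@H](C[C@]2(C)OC(=CC2=O)C(C)=C)[C@@H]1[C@H](O[Si](CC)(CC)CC)C=C | intermediate
25 | (4S,5S)-4-[(1R)-1-hydroxyprop-2-en-1-yl]-3-methylidene-5-{[(2S)-2-methyl-3-oxo-5-(prop-1-en-2-yl)-2,3-dihydrofuran-2-yl]methyl}oxolan-2-one | C=C1C(=O)O[C@@H](C[C@]2(C)OC(=CC2=O)C(C)=C)[C@@H]1[C@H](O)C=C | intermediate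
26 | (4Z,6R,7S,8S,10S)-6-hydroxy-3,10-epoxy-1-oxogermacra-2,4,11(13)-trien-12,8-olide | C=C1C(=O)O[C@H]2C[C@]3(C)OC(=CC3=O)/C(C)=C\[C@@H](O)[C@H]12 | intermediate
27 | tiglic acid ((2E)-2-methylbut-2-enoic acid) | C/C=C(\C)C(=O)O | starting material
28 | (4Z,6S,7R,8S,10S)-3,10-epoxy-6-[(2E)-2-methylbut-2-enoyloxy]-1-oxogermacra-2,4,11(13)-trien-12,8-olide (CNP0293168.2) | C=C1C(=O)O[C@H]2C[C@]3(C)OC(=CC3=O)/C(C)=C\[C@H](OC(=O)/C(C)=C/C)[C@H]12 | target

**Step count and weak points**

Total: 12 steps. Longest linear sequence: 8 steps (1–5, then 10–12, from (R)-lactic acid). The second branch (6–9, then 10–12) is 7 steps long.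

The three steps most likely to fail are 10, 11 and 12.

Step 10 is at risk because the anti and Felkin-type selectivities of the chromium addition are argued from models, and the γ-silyloxy allylchromium could eliminate or scramble. The fallback replaces the Barbier-type organochromium addition by a stereospecific allylboration. It sets out from 18: the vinylalane generated as in step 8 is trapped with ICH2Bpin instead of formaldehyde to give methyl (2Z,4R)-2-[(4,4,5,5-tetramethyl-1,3,2-dioxaborolan-2-yl)methyl]-4-(triethylsilyloxy)hexa-2,5-dienoate F1. F1 and 13 are heated in toluene at 60 °C (Sc(OTf)3 as catalyst if slow); the configurationally fixed boronate reacts through a closed chair and gives the same anti adduct. The same 1 M HCl work-up lactonises through 24 and desilylates, so the fallback comes back to the route at 25.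

Step 11 is at risk because it forms a trisubstituted olefin in a strained bridged ten-membered ring, and the free allylic alcohol can chelate the catalyst or isomerise to a ketone. The fallback closes the ring before O6 is unmasked. It sets out from 24, isolated from step 10 by a pH 7 work-up instead of HCl. Metathesis of this bulkier, non-isomerisable substrate gives (4Z,6R,7R,8S,10S)-3,10-epoxy-1-oxo-6-(triethylsilyloxy)germacra-2,4,11(13)-trien-12,8-olide F2. HF·pyridine in THF then frees the alcohol, and the fallback comes back at 26.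

Step 12 is at risk because tiglic acid is a weak Mitsunobu acid, the macrocyclic allylic alcohol is hindered, and elimination towards C7 or SN2′ attack can compete. The fallback replaces the redox condensation by activation and displacement. It sets out from 26: Ms2O and pyridine in CH2Cl2 at −20 °C give (4Z,6R,7R,8S,10S)-6-(methanesulfonyloxy)-3,10-epoxy-1-oxogermacra-2,4,11(13)-trien-12,8-olide F3. F3 is displaced with caesium tiglate (CsO2CC(CH3)=CHCH3, 18-crown-6, toluene, 40 °C) with inversion, and the fallback comes back at 28.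

**Further compounds**

F1 | step 10 | methyl (2Z,4R)-2-[(4,4,5,5-tetramethyl-1,3,2-dioxaborolan-2-yl)methyl]-4-(triethylsilyloxy)hexa-2,5-dienoate | C=C[C@@H](O[Si](CC)(CC)CC)/C=C(\C(=O)OC)CB1OC(C)(C)C(C)(C)O1
F2 | step 11 | (4Z,6R,7R,8S,10S)-3,10-epoxy-1-oxo-6-(triethylsilyloxy)germacra-2,4,11(13)-trien-12,8-olide | C=C1C(=O)O[C@H]2C[C@]3(C)OC(=CC3=O)/C(C)=C\[C@@H](O[Si](CC)(CC)CC)[C@H]12
F3 | step 12 | (4Z,6R,7R,8S,10S)-6-(methanesulfonyloxy)-3,10-epoxy-1-oxogermacra-2,4,11(13)-trien-12,8-olide | C=C1C(=O)O[C@H]2C[C@]3(C)OC(=CC3=O)/C(C)=C\[C@@H](OS(C)(=O)=O)[C@H]12
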